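**Plan**

- Numbering and feature: the chain runs from C1 (on ring B, 3,4-dihydroxy-5-methoxyphenyl) to C7 (on ring A, 4-hydroxy-3-methoxyphenyl). C1 and the carbinol C5 are both β to the C3 ketone, so the target is a 2-aryl-tetrahydropyran-4-one (oxygen bridging C1 and C5) opened reductively at its benzylic C1–O bond.
- Retrosynthesis: re-form C1–O and take C3 to the alcohol level, then cut C1–C2, C1–O and C3–O in a Prins sense. This gives an (R)-homoallylic alcohol (C2–C7 with ring A) and a ring-B benzaldehyde (C1); the alcohol is cut at C4–C5 into a 3-arylpropanal and an allyl metal.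
- Forward: eugenol is taken to the 3-arylpropanal and allylated (C4–C5). The Prins cyclisation joins both halves and closes the only new ring. Oxidation at C3, then hydrogenolysis with base-triggered retro-oxa-Michael opening, returns the open chain.
- Stereochemistry: the single stereocenter C5 (R) comes from reagent-controlled allylboration and its C–O bond is never broken. The ring stereocenters at C1 and C3 are temporary.

Key step: step 6

**Route**

Step 1
Reactants: 1 eugenol
Product: 2 4-allyl-1-(benzyloxy)-2-methoxybenzene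
Conditions: BnBr, K2CO3, DMF, rt
Reagents that add atoms: benzyl bromide, BrCc1ccccc1
Why: Williamson etherification, in which the phenoxide formed by K2CO3 displaces bromide from benzyl bromide (SN2) and the allyl group is inert.

Step 2
Reactants: 2 4-allyl-1-(benzyloxy)-2-methoxybenzene
Product: 4 3-[4-(benzyloxy)-3-methoxyphenyl]propan-1-ol, via B-alkyl-9-BBN adduct 3 (not isolated)
Conditions: 9-BBN (9-borabicyclo[3.3.1]nonane), THF, 0 °C → rt; then 3 M NaOH, 30% H2O2, 0 °C → rt
Reagents that add atoms: hydrogen peroxide, OO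
Why: Hydroboration–oxidation, in which the bulky borane places boron on the terminal alkene carbon and alkaline peroxide replaces boron by hydroxyl, so the primary alcohol should form with the aryl ethers untouched.

Step 3
Reactants: 4 3-[4-(benzyloxy)-3-methoxyphenyl]propan-1-ol
Product: 5 3-[4-(benzyloxy)-3-methoxyphenyl]propanal
Conditions: Dess–Martin periodinane, CH2Cl2, 0 °C → rt
Reagents that add atoms: none
Why: Dess–Martin oxidation should stop at the aldehyde under neutral anhydrous conditions and spare the electron-rich arene and the benzyl ether.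

Step 4
Reactants: 5 3-[4-(benzyloxy)-3-methoxyphenyl]propanal; 6 allylmagnesium bromide
Product: 8 (R)-1-[4-(benzyloxy)-3-methoxyphenyl]hex-5-en-3-ol, via borinate ester 7 (not isolated)
Conditions: (−)-Ipc2BOMe [from (+)-α-pinene], 6, Et2O, −78 °C → rt; then 5, −78 °C; then 3 M NaOH, 30% H2O2, rt
Reagents that add atoms: none
Why: Brown allylation, in which the B-allyldiisopinocampheylborane made in the flask transfers allyl through a closed six-membered chair transition state to the Si face of the aldehyde, setting C5 as R (allyl outranks the arylethyl chain) before oxidative work-up frees the alcohol.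

Step 5
Reactants: 9 3,4-dihydroxy-5-methoxybenzaldehyde
Product: 10 3,4-bis(benzyloxy)-5-methoxybenzaldehyde
Conditions: BnBr, K2CO3, DMF, 60 °C
Reagents that add atoms: benzyl bromide, BrCc1ccccc1
Why: Double Williamson etherification of both phenols; the aldehyde has no α-hydrogen and should survive the carbonate base.

Step 6
Reactants: 8 (R)-1-[4-(benzyloxy)-3-methoxyphenyl]hex-5-en-3-ol; 10 3,4-bis(benzyloxy)-5-methoxybenzaldehyde
Product: 12 (2R,4S,6R)-2-[3,4-bis(benzyloxy)-5-methoxyphenyl]-6-{2-[4-(benzyloxy)-3-methoxyphenyl]ethyl}tetrahydropyran-4-ol, via trifluoroacetate ester 11 (not isolated)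
Conditions: CF3CO2H, CH2Cl2, 0 °C → rt; concentrate; K2CO3 (cat.), MeOH, rt
Reagents that add atoms: trifluoroacetic acid, OC(=O)C(F)(F)F (its oxygen becomes the hydroxyl oxygen at chain C3)
Why: Acid-mediated Prins cyclisation: 8 and 10 form a hemiacetal that ionises to an (E)-oxocarbenium ion conjugated with ring B, the terminal alkene carbon C2 attacks C1, and the tetrahydropyranyl cation at C3 is captured by trifluoroacetate to give 11, which methanolysis converts to 12; the closest known reaction type is the CF3CO2H-promoted Prins cyclisation of homoallylic alcohols with aldehydes to all-cis 2,6-disubstituted tetrahydropyran-4-ols. The single ring (O, C1–C5) closes in a 6-endo-trig mode through a chair transition state. C1 is set by the (E)-geometry of the oxocarbenium ion with the C5 arylethyl chain equatorial, which puts the aryl group equatorial and cis to that chain, and C3 is set by equatorial capture of the delocalised cation, so all three ring substituents should be cis. The selectivity that matters is retention of the C5 configuration and clean cross-coupling without allyl transfer, since C1 and C3 are erased later. The substrate secures this because the carbinol carbon is alkyl-substituted and cannot ionise, and because any 2-oxonia-Cope partner is the less stable non-conjugated oxocarbenium ion, which returns through the same chair with chirality transfer. The para oxygen of ring B is twisted by its two neighbours, which should keep the oxocarbenium ion electrophilic enough for the alkene to trap it.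

Step 7
Reactants: 12 (2R,4S,6R)-2-[3,4-bis(benzyloxy)-5-methoxyphenyl]-6-{2-[4-(benzyloxy)-3-methoxyphenyl]ethyl}tetrahydropyran-4-ol
Product: 13 (2R,6R)-2-[3,4-bis(benzyloxy)-5-methoxyphenyl]-6-{2-[4-(benzyloxy)-3-methoxyphenyl]ethyl}tetrahydropyran-4-one
Conditions: Dess–Martin periodinane, CH2Cl2, rt
Reagents that add atoms: none
Why: Dess–Martin oxidation of the secondary alcohol under neutral conditions should give the β-alkoxy ketone without elimination, and it deliberately removes the temporary stereocenter at chain C3.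

Step 8
Reactants: 13 (2R,6R)-2-[3,4-bis(benzyloxy)-5-methoxyphenyl]-6-{2-[4-(benzyloxy)-3-methoxyphenyl]ethyl}tetrahydropyran-4-one
Product: 16 (R)-1-(3,4-dihydroxy-5-methoxyphenyl)-5-hydroxy-7-(4-hydroxy-3-methoxyphenyl)heptan-3-one, via triphenolic tetrahydropyranone 14 (not isolated), via ring-opened aryl enone 15 (not isolated)
Conditions: H2 (1 atm), 10% Pd/C, EtOAc–MeOH, rt; then K2CO3 (cat.), H2 kept on, rt; AcOH quench before exposure to air
Reagents that add atoms: none
Why: Proposed new method: hydrogenolysis over Pd/C first removes the three benzyl ethers (standard) to give 14; catalytic base then enolises the ketone toward C2 and the enolate expels the ring oxygen from benzylic C1 (E1cB retro-oxa-Michael), which should be preferred over expulsion from C5 because only this path gives an enone conjugated with ring B, whose para-phenoxide makes 15 a vinylogous carboxylate that does not reclose; Pd/H2 then saturates C1=C2 irreversibly and drains the equilibrium while the C5–O bond and its configuration stay untouched; the closest known reaction types are the alkaline catalytic hydrogenation of flavanones to dihydrochalcones and the base-mediated oxa-Michael/retro-oxa-Michael equilibration of 2,6-disubstituted tetrahydropyran-4-ones.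

**Compound list**

1 | eugenol | COc1cc(CC=C)ccc1O | starting material
2 | 4-allyl-1-(benzyloxy)-2-methoxybenzene | COc1cc(CC=C)ccc1OCc1ccccc1 | intermediate
3 | 9-{3-[4-(benzyloxy)-3-methoxyphenyl]propyl}-9-borabicyclo[3.3.1]nonane | COc1cc(CCCB2C3CCCC2CCC3)ccc1OCc1ccccc1 | intermediate
4 | 3-[4-(benzyloxy)-3-methoxyphenyl]propan-1-ol | COc1cc(CCCO)ccc1OCc1ccccc1 | intermediate
5 | 3-[4-(benzyloxy)-3-methoxyphenyl]propanal | COc1cc(CCC=O)ccc1OCc1ccccc1 | intermediate
6 | allylmagnesium bromide | C=CC[Mg]Br | starting material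
7 | (R)-1-[4-(benzyloxy)-3-methoxyphenyl]hex-5-en-3-yl diisopinocampheylborinate | COc1cc(CC[C@@H](OB([C@@H]2C[C@@H]3C[C@H]([C@H]2C)C3(C)C)[C@@H]2C[C@@H]3C[C@H]([C@H]2C)C3(C)C)CC=C)ccc1OCc1ccccc1 | intermediate
8 | (R)-1-[4-(benzyloxy)-3-methoxyphenyl]hex-5-en-3-ol | COc1cc(CC[C@@H](O)CC=C)ccc1OCc1ccccc1 | intermediate
9 | 3,4-dihydroxy-5-methoxybenzaldehyde | COc1cc(C=O)cc(O)c1O | starting material
10 | 3,4-bis(benzyloxy)-5-methoxybenzaldehyde | COc1cc(C=O)cc(OCc2ccccc2)c1OCc1ccccc1 | intermediate
11 | (2R,4S,6R)-2-[3,4-bis(benzyloxy)-5-methoxyphenyl]-6-{2-[4-(benzyloxy)-3-methoxyphenyl]ethyl}tetrahydropyran-4-yl trifluoroacetate | O1[C@@H](c2cc(OC)c(OCc3ccccc3)c(OCc3ccccc3)c2)C[C@@H](OC(=O)C(F)(F)F)C[C@H]1CCc1ccc(OCc2ccccc2)c(OC)c1 | intermediate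
12 | (2R,4S,6R)-2-[3,4-bis(benzyloxy)-5-methoxyphenyl]-6-{2-[4-(benzyloxy)-3-methoxyphenyl]ethyl}tetrahydropyran-4-ol (all-cis) | O1[C@@H](c2cc(OC)c(OCc3ccccc3)c(OCc3ccccc3)c2)C[C@@H](O)C[C@H]1CCc1ccc(OCc2ccccc2)c(OC)c1 | intermediate
13 | (2R,6R)-2-[3,4-bis(benzyloxy)-5-methoxyphenyl]-6-{2-[4-(benzyloxy)-3-methoxyphenyl]ethyl}tetrahydropyran-4-one (2,6-cis) | O1[C@@H](c2cc(OC)c(OCc3ccccc3)c(OCc3ccccc3)c2)CC(=O)C[C@H]1CCc1ccc(OCc2ccccc2)c(OC)c1 | intermediate
14 | (2R,6R)-2-(3,4-dihydroxy-5-methoxyphenyl)-6-[2-(4-hydroxy-3-methoxyphenyl)ethyl]tetrahydropyran-4-one | O1[C@@H](c2cc(OC)c(O)c(O)c2)CC(=O)C[C@H]1CCc1ccc(O)c(OC)c1 | intermediate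
15 | (R,E)-1-(3,4-dihydroxy-5-methoxyphenyl)-5-hydroxy-7-(4-hydroxy-3-methoxyphenyl)hept-1-en-3-one | COc1cc(CC[C@@H](O)CC(=O)/C=C/c2cc(O)c(O)c(OC)c2)ccc1O | intermediate
16 | (R)-1-(3,4-dihydroxy-5-methoxyphenyl)-5-hydroxy-7-(4-hydroxy-3-methoxyphenyl)heptan-3-one (CNP0248502.1) | COc1cc(CC[C@@H](O)CC(=O)CCc2cc(O)c(O)c(OC)c2)ccc1O | target

**Step count**

Total: 8 steps. Longest linear sequence: 7 steps (steps 1, 2, 3, 4, 6, 7, 8, from eugenol).

**Steps most likely to fail**

1. Step 8. The retro-oxa-Michael opening may be slow under such mild base, or may be diverted toward expulsion of oxygen from C5. The β-hydroxy ketone product may also dehydrate or undergo retro-aldol cleavage under base, and hydrogenation would then remove the C5 oxygen or erode its configuration.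
   Fallback (cationic instead of anionic opening, known chemistry): the detour sets out from 13. Ionic hydrogenation with Et3SiH and CF3CO2H in CH2Cl2 at 0 °C should ionise only the benzylic C1–O bond, giving a cation stabilised by the para benzyloxy group, and deliver hydride to C1. This gives (R)-1-[3,4-bis(benzyloxy)-5-methoxyphenyl]-7-[4-(benzyloxy)-3-methoxyphenyl]-5-hydroxyheptan-3-one F1. Neutral hydrogenolysis of its three benzyl ethers (H2, Pd/C, EtOAc, rt), conditions a β-hydroxy ketone tolerates, returns to the route at 16.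

2. Step 6. Capture of the stabilised aryl oxocarbenium ion by the alkene may be slow, which leaves time for oxonia-Cope allyl transfer, side-chain exchange and erosion of the C5 configuration. The aryl benzyl ethers may also be partly lost in CF3CO2H.
   Fallback (oxocarbenium ion generated from an α-acetoxy ether instead of by reversible condensation): the detour sets out from 8 and 10.
   - Pinnick oxidation of 10 (NaClO2, NaH2PO4, 2-methyl-2-butene, tBuOH–H2O) should give 3,4-bis(benzyloxy)-5-methoxybenzoic acid F2.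
   - Steglich esterification with 8 (DCC, DMAP, CH2Cl2) gives (R)-1-[4-(benzyloxy)-3-methoxyphenyl]hex-5-en-3-yl 3,4-bis(benzyloxy)-5-methoxybenzoate F3.
   - Reductive acetylation (iBu2AlH, CH2Cl2, −78 °C; then Ac2O, pyridine, DMAP) gives the α-acetoxy ether [3,4-bis(benzyloxy)-5-methoxyphenyl]{[(R)-1-(4-(benzyloxy)-3-methoxyphenyl)hex-5-en-3-yl]oxy}methyl acetate F4, as a mixture of acetal epimers.
   - Prins cyclisation under BF3·OEt2 and AcOH (CH2Cl2–hexane, 0 °C) gives (2R,4S,6R)-2-[3,4-bis(benzyloxy)-5-methoxyphenyl]-6-{2-[4-(benzyloxy)-3-methoxyphenyl]ethyl}tetrahydropyran-4-yl acetate F5. No strong protic acid is present and no free aldehyde is available for exchange.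
   - Methanolysis (K2CO3, MeOH) returns to the route at 12.

3. Step 4. Facial discrimination in the allyl transfer may be incomplete, and because the target has only this stereocenter no later step can raise the enantiomeric purity. Separation from isopinocampheol may also cost material.
   Fallback (asymmetric hydrogenation in place of asymmetric allylation): the detour sets out from 5.
   - Roskamp homologation (ethyl diazoacetate, SnCl2 cat., CH2Cl2) should give ethyl 5-[4-(benzyloxy)-3-methoxyphenyl]-3-oxopentanoate F6.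
   - Noyori hydrogenation (H2, RuCl2[(R)-BINAP], EtOH) gives ethyl (R)-5-[4-(benzyloxy)-3-methoxyphenyl]-3-hydroxypentanoate F7, in the same sense as methyl acetoacetate gives the (R)-hydroxy ester.
   - Silylation (TBSCl, imidazole, DMF) gives ethyl (R)-5-[4-(benzyloxy)-3-methoxyphenyl]-3-[(tert-butyldimethylsilyl)oxy]pentanoate F8.
   - Partial reduction (iBu2AlH, CH2Cl2, −78 °C) gives (R)-5-[4-(benzyloxy)-3-methoxyphenyl]-3-[(tert-butyldimethylsilyl)oxy]pentanal F9.
   - Wittig methylenation (Ph3P=CH2, THF, 0 °C) gives (R)-{1-[4-(benzyloxy)-3-methoxyphenyl]hex-5-en-3-yl}oxy(tert-butyl)dimethylsilane F10.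
   - Desilylation (Bu4NF, THF) returns to the route at 8.

**Further compounds**

F1 | step 8 | (R)-1-[3,4-bis(benzyloxy)-5-methoxyphenyl]-7-[4-(benzyloxy)-3-methoxyphenyl]-5-hydroxyheptan-3-one | COc1cc(CC[C@@H](O)CC(=O)CCc2cc(OC)c(OCc3ccccc3)c(OCc3ccccc3)c2)ccc1OCc1ccccc1
F2 | step 6 | 3,4-bis(benzyloxy)-5-methoxybenzoic acid | COc1cc(C(=O)O)cc(OCc2ccccc2)c1OCc1ccccc1
F3 | step 6 | (R)-1-[4-(benzyloxy)-3-methoxyphenyl]hex-5-en-3-yl 3,4-bis(benzyloxy)-5-methoxybenzoate | COc1cc(CC[C@@H](OC(=O)c2cc(OC)c(OCc3ccccc3)c(OCc3ccccc3)c2)CC=C)ccc1OCc1ccccc1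
F4 | step 6 | [3,4-bis(benzyloxy)-5-methoxyphenyl]{[(R)-1-(4-(benzyloxy)-3-methoxyphenyl)hex-5-en-3-yl]oxy}methyl acetate (acetal epimers) | COc1cc(CC[C@@H](OC(OC(C)=O)c2cc(OC)c(OCc3ccccc3)c(OCc3ccccc3)c2)CC=C)ccc1OCc1ccccc1
F5 | step 6 | (2R,4S,6R)-2-[3,4-bis(benzyloxy)-5-methoxyphenyl]-6-{2-[4-(benzyloxy)-3-methoxyphenyl]ethyl}tetrahydropyran-4-yl acetate | O1[C@@H](c2cc(OC)c(OCc3ccccc3)c(OCc3ccccc3)c2)C[C@@H](OC(C)=O)C[C@H]1CCc1ccc(OCc2ccccc2)c(OC)c1
F6 | step 4 | ethyl 5-[4-(benzyloxy)-3-methoxyphenyl]-3-oxopentanoate | COc1cc(CCC(=O)CC(=O)OCC)ccc1OCc1ccccc1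
F7 | step 4 | ethyl (R)-5-[4-(benzyloxy)-3-methoxyphenyl]-3-hydroxypentanoate | COc1cc(CC[C@@H](O)CC(=O)OCC)ccc1OCc1ccccc1
F8 | step 4 | ethyl (R)-5-[4-(benzyloxy)-3-methoxyphenyl]-3-[(tert-butyldimethylsilyl)oxy]pentanoate | COc1cc(CC[C@@H](O[Si](C)(C)C(C)(C)C)CC(=O)OCC)ccc1OCc1ccccc1
F9 | step 4 | (R)-5-[4-(benzyloxy)-3-methoxyphenyl]-3-[(tert-butyldimethylsilyl)oxy]pentanal | COc1cc(CC[C@@H](O[Si](C)(C)C(C)(C)C)CC=O)ccc1OCc1ccccc1
F10 | step 4 | (R)-{1-[4-(benzyloxy)-3-methoxyphenyl]hex-5-en-3-yl}oxy(tert-butyl)dimethylsilane | COc1cc(CC[C@@H](O[Si](C)(C)C(C)(C)C)CC=C)ccc1OCc1ccccc1
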